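**Retrosynthetic overview**

1. Numbering: naphthalene half C1–C8a (OH on C1 and C8, acetyl on C2, methyl on C3); dihydronaphthalene half C1'–C8a' (carbinol C1', acetyl on C2', methyl on C3', phenol on C8'); the halves are joined C7–C7'.
2. Last disconnection: the trans ketol ring C1'(OH)–C2'(acetyl)–C3'(Me)=C4' is the anti SN2' ring-opening product of a 1,4-epoxy-1,4-dihydronaphthalene (temporary bridge C1'–O–C4') with an acetyl-anion equivalent; the bridge comes from an aryne/3-methylfuran cycloaddition.
3. Key disconnection: C7–C7' together with C8'–O, both made on a C7'≡C8' aryne by addition of the C7 naphthylmagnesium reagent and oxidation of the resulting C8'–Mg bond.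
4. Enabling feature: C7'(aryl), C8'(OH), C8a' and C4a' are four contiguous carbons of the primed benzene ring, i.e. the sites of two adjacent arynes (a 1,3-benzdiyne from 3,6-diiodocatechol); the strained oxygen-bridged ring fused at C8a'/C4a' by the first aryne lies beside C8' and steers the aryl group to C7' and the oxygen to C8' in the second.
5. Ring order: primed benzene ring (bought) → oxygen-bridged ring (step 4); naphthalene C1–C4 ring by Staunton–Weinreb annulation (step 6); biaryl bond (step 10); bridge opened to the dihydronaphthalene ring (step 12).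

Key step: step 10

Assumption: the stereodescriptors of the target are read as (1'S,2'R), which places the C1' hydroxyl and the C2' acetyl group trans.

Abbreviations in names: ArA = 7-[1-(tert-butyldimethylsilyloxy)ethenyl]-6-methyl-1,8-(di-tert-butylsilanediyldioxy)naphthalen-2-yl (the naphthalene half bonded through its C7, O1 and O8 bridged by Si(t-Bu)2); ArK = the same group with acetyl in place of the silyloxyethenyl group. In the oxygen-bridged intermediates systematic locants C1, C2, C3, C4, C5, C6 correspond to C4', C3', C2', C1', C8', C7'.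

**Route**

Step 1
Reactants: 1 1,2-dimethoxybenzene
Product: 2 1,4-diiodo-2,3-dimethoxybenzene
Conditions: n-BuLi (3 equiv), TMEDA, Et2O, 25 °C to reflux; then I2, THF, −78 to 25 °C
Reagents that add atoms: iodine ([I][I])
Why: The two methoxy groups direct a double ortho-lithiation to C3 and C6 (directed ortho-metalation) and iodine quench of the dilithio species should give the 1,4-diiodide.

Step 2
Reactants: 2 1,4-diiodo-2,3-dimethoxybenzene
Product: 3 3,6-diiodobenzene-1,2-diol
Conditions: BBr3, CH2Cl2, −78 to 25 °C; H2O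
Reagents that add atoms: none
Why: Lewis-acid cleavage of both aryl methyl ethers by BBr3 leaves the C–I bonds untouched.

Step 3
Reactants: 3 3,6-diiodobenzene-1,2-diol
Product: 4 3,6-diiodo-1,2-phenylene bis(4-chlorobenzenesulfonate)
Conditions: 4-ClC6H4SO2Cl (2.2 equiv), Et3N, DMAP (cat.), CH2Cl2, 0 to 25 °C
Reagents that add atoms: 4-chlorobenzenesulfonyl chloride (O=S(=O)(Cl)c1ccc(Cl)cc1)
Why: O-Sulfonylation gives leaving groups that tolerate a neighbouring aryl–magnesium bond at −78 °C and are expelled on warming, which is what both aryne events need.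

Step 4
Reactants: 4 3,6-diiodo-1,2-phenylene bis(4-chlorobenzenesulfonate); 5 3-methylfuran
Product: 8 rac-6-iodo-2-methyl-1,4-dihydro-1,4-epoxynaphthalen-5-yl 4-chlorobenzenesulfonate, via arylmagnesium chloride 6 (not isolated), via aryne 7 (not isolated)
Conditions: i-PrMgCl·LiCl (1.0 equiv), THF, −78 °C; 5 (5 equiv), −78 to 25 °C; chromatography
Reagents that add atoms: none
Why: Iodine–magnesium exchange at one of the two equivalent C–I bonds and loss of the neighbouring sulfonate on warming give aryne 7, whose Diels–Alder reaction with 3-methylfuran should join the more nucleophilic furan C2 (next to the methyl group) to the more electrophilic aryne carbon remote from the σ-withdrawing sulfonate, which places the methyl group on C3' beside the distal bridgehead C4'; the minor methyl regioisomer is removed by chromatography and the two bridgehead centres form as a racemic pair because the bridge can only be cis.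

Step 5
Reactants: 8 rac-6-iodo-2-methyl-1,4-dihydro-1,4-epoxynaphthalen-5-yl 4-chlorobenzenesulfonate
Product: 9 (1R,4S)-6-iodo-2-methyl-1,4-dihydro-1,4-epoxynaphthalen-5-yl 4-chlorobenzenesulfonate
Conditions: preparative SFC on a chiral stationary phase (amylose tris(3,5-dimethylphenylcarbamate)), CO2/i-PrOH
Reagents that add atoms: none
Why: Chromatographic resolution on a chiral stationary phase separates the enantiomers of the rigid bicycle; the (1R,4S) enantiomer, whose bridgehead C4 becomes C1' with the configuration of the target, is carried on, and its absolute configuration can be confirmed by anomalous-dispersion X-ray diffraction because iodine, sulfur and chlorine are present.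

Step 6
Reactants: 10 ethyl 2-methoxy-6-methylbenzoate; 11 (E)-4-methoxypent-3-en-2-one
Product: 12 1-(1-hydroxy-8-methoxy-3-methylnaphthalen-2-yl)ethan-1-one
Conditions: LiN(i-Pr)2 (2.2 equiv), THF, −78 °C; 11; −78 to 25 °C; aq. HCl
Reagents that add atoms: none
Why: Staunton–Weinreb annulation: the laterally lithiated toluate adds in Michael fashion to the β-methoxy enone, the enolate closes onto the ester and loss of methoxide aromatises the new C1–C4 ring with acetyl on C2 and methyl on C3.

Step 7
Reactants: 12 1-(1-hydroxy-8-methoxy-3-methylnaphthalen-2-yl)ethan-1-one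
Product: 13 1-(1,8-dihydroxy-3-methylnaphthalen-2-yl)ethan-1-one
Conditions: BBr3, CH2Cl2, −78 to 0 °C; H2O
Reagents that add atoms: none
Why: BBr3 cleaves the peri methyl ether (Lewis-acid aryl ether cleavage) while the chelated hydroxy ketone is only complexed and is released on aqueous work-up.

Step 8
Reactants: 13 1-(1,8-dihydroxy-3-methylnaphthalen-2-yl)ethan-1-one
Product: 14 1-(7-bromo-1,8-dihydroxy-3-methylnaphthalen-2-yl)ethan-1-one
Conditions: NBS (1.0 equiv), i-Pr2NH (10 mol %), CH2Cl2, 0 °C
Reagents that add atoms: N-bromosuccinimide (O=C1CCC(=O)N1Br)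
Why: Amine-mediated ortho-bromination of a naphthol: bromine is delivered through a hydrogen-bonded N-bromoamine to the position ortho to the free 8-OH, and the ring that carries the chelated acetyl group is deactivated, so C7 should be substituted.

Step 9
Reactants: 14 1-(7-bromo-1,8-dihydroxy-3-methylnaphthalen-2-yl)ethan-1-one
Product: 16 {1-[7-bromo-3-methyl-1,8-(di-tert-butylsilanediyldioxy)naphthalen-2-yl]ethenyl}oxy(tert-butyl)dimethylsilane, via silylene ketone 15 (not isolated)
Conditions: t-Bu2Si(OTf)2 (1.1 equiv), 2,6-lutidine, CH2Cl2, 0 to 25 °C; then TBSOTf (1.5 equiv), Et3N, 0 °C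
Reagents that add atoms: di-tert-butylsilyl bis(trifluoromethanesulfonate) (CC(C)(C)[Si](OS(=O)(=O)C(F)(F)F)(OS(=O)(=O)C(F)(F)F)C(C)(C)C); tert-butyldimethylsilyl trifluoromethanesulfonate (CC(C)(C)[Si](C)(C)OS(=O)(=O)C(F)(F)F)
Why: The peri diol closes a six-membered silylene and soft enolisation converts the hindered methyl ketone into its silyl enol ether, so no acidic hydrogen or electrophilic carbonyl enters the Grignard chemistry, and a silicon locked between O1 and O8 cannot migrate to a neighbouring carbanion.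

Step 10
Reactants: 16 {1-[7-bromo-3-methyl-1,8-(di-tert-butylsilanediyldioxy)naphthalen-2-yl]ethenyl}oxy(tert-butyl)dimethylsilane; 9 (1R,4S)-6-iodo-2-methyl-1,4-dihydro-1,4-epoxynaphthalen-5-yl 4-chlorobenzenesulfonate
Product: 22 (1R,4S)-6-ArA-2-methyl-1,4-dihydro-1,4-epoxynaphthalen-5-ol, via naphthylmagnesium bromide 17 (not isolated), via magnesiated sulfonate 18 (not isolated), via aryne 19 (not isolated), via biaryl Grignard reagent 20 (not isolated), via biaryl boronate 21 (not isolated)
Conditions: 16, Mg, LiCl, THF, 25 °C (gives 17); in a second flask 9, i-PrMgCl·LiCl (1.05 equiv), THF, −78 °C; add 17 (1.3 equiv), −78 to 25 °C; B(OMe)3, −78 to 25 °C; Me3NO, 25 to 50 °C; pH 7 buffer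
Reagents that add atoms: trimethylamine N-oxide (C[N+](C)(C)[O-])
Why: Iodine–magnesium exchange on 9 gives 18, which on warming expels the sulfonate to give the C7'≡C8' aryne 19; the naphthyl Grignard reagent 17 adds across it (carbomagnesiation of an aryne by an aryl Grignard reagent with electrophilic quench is the closest known reaction type) to give 20, and borylation followed by N-oxide oxidation turns the C8'–Mg bond into the phenol of 22, so the biaryl bond and the neighbouring C–O bond are made in one flask. No ring is closed and no stereocentre is formed; the bridgehead centres C1' and C4' fixed in step 5 are not touched. The selectivity needed is regiochemical, aryl on C7' and metal on C8': the strained oxygen-bridged ring fused at C8a' compresses the internal angle at the adjacent aryne carbon C8' and opens it at C7', so the nucleophile should attack the more linear and more electrophilic C7'. The carbanion developing at C8' is further favoured by the σ-withdrawing benzylic C1'–O bond and by chelation of magnesium to the bridging oxygen, and C7' is also the sterically open position. Chemoselectivity rests on the far higher electrophilicity of the aryne compared with the trisubstituted bicyclic alkene, and the sulfonate is the temporary group that makes the event possible and leaves as a magnesium salt.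

Step 11
Reactants: 22 (1R,4S)-6-ArA-2-methyl-1,4-dihydro-1,4-epoxynaphthalen-5-ol
Product: 23 tert-butyl{[(1R,4S)-6-ArA-2-methyl-1,4-dihydro-1,4-epoxynaphthalen-5-yl]oxy}dimethylsilane
Conditions: TBSCl, imidazole, DMF, 25 °C
Reagents that add atoms: tert-butyl(chloro)dimethylsilane (CC(C)(C)[Si](C)(C)Cl)
Why: Silylation under non-acidic conditions masks the phenol so that no phenoxide next to the strained benzylic C1'–O bond can open the bridge in step 12.

Step 12
Reactants: 23 tert-butyl{[(1R,4S)-6-ArA-2-methyl-1,4-dihydro-1,4-epoxynaphthalen-5-yl]oxy}dimethylsilane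
Product: 24 (1S,2R)-7-ArA-8-(tert-butyldimethylsilyloxy)-2-(1-ethoxyethenyl)-3-methyl-1,2-dihydronaphthalen-1-ol
Conditions: CH2=CHOEt, t-BuLi, THF, −78 to 0 °C; MgBr2·OEt2, −78 °C; CuCl (10 mol %), PPh3 (20 mol %), 23, toluene/THF, −40 to 25 °C; NH4Cl/NH3 buffer (pH 8)
Reagents that add atoms: (1-ethoxyvinyl)magnesium bromide (CCOC(=C)[Mg]Br)
Why: Copper-catalysed anti SN2' ring opening of an oxabenzonorbornadiene by a Grignard reagent: the organocopper species (monovalent copper) attacks the unsubstituted alkene carbon C2' on the face opposite the oxygen bridge while the C4'–O bond breaks, so C1' keeps its oxygen and its configuration (1'S), the new C2' centre is formed trans to it (2'R), and the methyl group on C3' excludes attack at the other alkene carbon.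

Step 13
Reactants: 24 (1S,2R)-7-ArA-8-(tert-butyldimethylsilyloxy)-2-(1-ethoxyethenyl)-3-methyl-1,2-dihydronaphthalen-1-ol
Product: 25 1-[(1S,2R)-7-ArK-8-(tert-butyldimethylsilyloxy)-1-hydroxy-3-methyl-1,2-dihydronaphthalen-2-yl]ethan-1-one
Conditions: aq. oxalic acid (0.1 M), THF, 0 to 25 °C
Reagents that add atoms: water (O)
Why: Enol ether hydrolysis: protonation of the electron-rich 1,1-disubstituted enol ether at its CH2 terminus should be much faster than ionisation of the C1' carbinol (whose ortho oxygen is still silylated), so mild acid releases the C2' acetyl group and also hydrolyses the silyl enol ether on the naphthalene without touching C1' or epimerising C2'.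

Step 14
Reactants: 25 1-[(1S,2R)-7-ArK-8-(tert-butyldimethylsilyloxy)-1-hydroxy-3-methyl-1,2-dihydronaphthalen-2-yl]ethan-1-one
Product: 26 1-[(1S,2R)-7-(7-acetyl-1,8-dihydroxy-6-methylnaphthalen-2-yl)-1,8-dihydroxy-3-methyl-1,2-dihydronaphthalen-2-yl]ethan-1-one
Conditions: Bu4NF, AcOH (1:1.2), THF, 0 °C
Reagents that add atoms: none
Why: Acetic-acid-buffered fluoride cleaves the aryl silyl ether and the silylene without free phenoxide or alkoxide building up, which avoids retro-aldol cleavage or elimination of the β-hydroxy ketone; a silyl group that may have shifted from O8' to O1' in step 12 is removed all the same.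

**Compound list**

1 | 1,2-dimethoxybenzene | COc1ccccc1OC | starting material
2 | 1,4-diiodo-2,3-dimethoxybenzene | COc1c(I)ccc(I)c1OC | intermediate
3 | 3,6-diiodobenzene-1,2-diol | Oc1c(I)ccc(I)c1O | intermediate
4 | 3,6-diiodo-1,2-phenylene bis(4-chlorobenzenesulfonate) | Clc1ccc(cc1)S(=O)(=O)Oc1c(I)ccc(I)c1OS(=O)(=O)c1ccc(Cl)cc1 | intermediate
5 | 3-methylfuran | Cc1ccoc1 | starting material
6 | [2,3-bis(4-chlorophenylsulfonyloxy)-4-iodophenyl]magnesium chloride | Clc1ccc(cc1)S(=O)(=O)Oc1c(I)ccc([Mg]Cl)c1OS(=O)(=O)c1ccc(Cl)cc1 | intermediate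
7 | 3-(4-chlorophenylsulfonyloxy)-4-iodobenzyne | Clc1ccc(cc1)S(=O)(=O)OC1=C(I)C=CC#C1 | intermediate
8 | rac-6-iodo-2-methyl-1,4-dihydro-1,4-epoxynaphthalen-5-yl 4-chlorobenzenesulfonate (racemate; bridge necessarily cis) | Ic1ccc2c(c1OS(=O)(=O)c1ccc(Cl)cc1)C1OC2C(C)=C1 | intermediate
9 | (1R,4S)-6-iodo-2-methyl-1,4-dihydro-1,4-epoxynaphthalen-5-yl 4-chlorobenzenesulfonate | Ic1ccc2c(c1OS(=O)(=O)c1ccc(Cl)cc1)[C@H]1O[C@@H]2C(C)=C1 | intermediate
10 | ethyl 2-methoxy-6-methylbenzoate | CCOC(=O)c1c(C)cccc1OC | starting material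
11 | (E)-4-methoxypent-3-en-2-one | CO/C(C)=C/C(C)=O | starting material
12 | 1-(1-hydroxy-8-methoxy-3-methylnaphthalen-2-yl)ethan-1-one | CC(=O)c1c(C)cc2cccc(OC)c2c1O | intermediate
13 | 1-(1,8-dihydroxy-3-methylnaphthalen-2-yl)ethan-1-one | CC(=O)c1c(C)cc2cccc(O)c2c1O | intermediate
14 | 1-(7-bromo-1,8-dihydroxy-3-methylnaphthalen-2-yl)ethan-1-one | CC(=O)c1c(C)cc2ccc(Br)c(O)c2c1O | intermediate
15 | 1-[7-bromo-3-methyl-1,8-(di-tert-butylsilanediyldioxy)naphthalen-2-yl]ethan-1-one | CC(=O)c1c(C)cc2ccc(Br)c3O[Si](C(C)(C)C)(C(C)(C)C)Oc1c23 | intermediate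
16 | {1-[7-bromo-3-methyl-1,8-(di-tert-butylsilanediyldioxy)naphthalen-2-yl]ethenyl}oxy(tert-butyl)dimethylsilane | C=C(O[Si](C)(C)C(C)(C)C)c1c(C)cc2ccc(Br)c3O[Si](C(C)(C)C)(C(C)(C)C)Oc1c23 | intermediate
17 | ArA–magnesium bromide | C=C(O[Si](C)(C)C(C)(C)C)c1c(C)cc2ccc([Mg]Br)c3O[Si](C(C)(C)C)(C(C)(C)C)Oc1c23 | intermediate
18 | [(1R,4S)-5-(4-chlorophenylsulfonyloxy)-2-methyl-1,4-dihydro-1,4-epoxynaphthalen-6-yl]magnesium chloride | Cl[Mg]c1ccc2c(c1OS(=O)(=O)c1ccc(Cl)cc1)[C@H]1O[C@@H]2C(C)=C1 | intermediate
19 | (1R,4S)-5,6-didehydro-2-methyl-1,4-dihydro-1,4-epoxynaphthalene (aryne) | C1#CC=CC2=C1[C@H]1O[C@@H]2C(C)=C1 | intermediate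
20 | [(1R,4S)-6-ArA-2-methyl-1,4-dihydro-1,4-epoxynaphthalen-5-yl]magnesium bromide | Br[Mg]c1c(-c2ccc3cc(C)c(C(=C)O[Si](C)(C)C(C)(C)C)c4O[Si](C(C)(C)C)(C(C)(C)C)Oc2c34)ccc2c1[C@H]1O[C@@H]2C(C)=C1 | intermediate
21 | dimethyl [(1R,4S)-6-ArA-2-methyl-1,4-dihydro-1,4-epoxynaphthalen-5-yl]boronate | COB(OC)c1c(-c2ccc3cc(C)c(C(=C)O[Si](C)(C)C(C)(C)C)c4O[Si](C(C)(C)C)(C(C)(C)C)Oc2c34)ccc2c1[C@H]1O[C@@H]2C(C)=C1 | intermediate
22 | (1R,4S)-6-ArA-2-methyl-1,4-dihydro-1,4-epoxynaphthalen-5-ol | Oc1c(-c2ccc3cc(C)c(C(=C)O[Si](C)(C)C(C)(C)C)c4O[Si](C(C)(C)C)(C(C)(C)C)Oc2c34)ccc2c1[C@H]1O[C@@H]2C(C)=C1 | intermediate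
23 | tert-butyl{[(1R,4S)-6-ArA-2-methyl-1,4-dihydro-1,4-epoxynaphthalen-5-yl]oxy}dimethylsilane | CC(C)(C)[Si](C)(C)Oc1c(-c2ccc3cc(C)c(C(=C)O[Si](C)(C)C(C)(C)C)c4O[Si](C(C)(C)C)(C(C)(C)C)Oc2c34)ccc2c1[C@H]1O[C@@H]2C(C)=C1 | intermediate
24 | (1S,2R)-7-ArA-8-(tert-butyldimethylsilyloxy)-2-(1-ethoxyethenyl)-3-methyl-1,2-dihydronaphthalen-1-ol | CC(C)(C)[Si](C)(C)Oc1c(-c2ccc3cc(C)c(C(=C)O[Si](C)(C)C(C)(C)C)c4O[Si](C(C)(C)C)(C(C)(C)C)Oc2c34)ccc2c1[C@@H](O)[C@H](C(=C)OCC)C(C)=C2 | intermediate
25 | 1-[(1S,2R)-7-ArK-8-(tert-butyldimethylsilyloxy)-1-hydroxy-3-methyl-1,2-dihydronaphthalen-2-yl]ethan-1-one | CC(C)(C)[Si](C)(C)Oc1c(-c2ccc3cc(C)c(C(C)=O)c4O[Si](C(C)(C)C)(C(C)(C)C)Oc2c34)ccc2c1[C@@H](O)[C@H](C(C)=O)C(C)=C2 | intermediate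
26 | 1-[(1S,2R)-7-(7-acetyl-1,8-dihydroxy-6-methylnaphthalen-2-yl)-1,8-dihydroxy-3-methyl-1,2-dihydronaphthalen-2-yl]ethan-1-one | CC(=O)c1c(C)cc2ccc(-c3ccc4c(c3O)[C@@H](O)[C@H](C(C)=O)C(C)=C4)c(O)c2c1O | target

**Step count and risks**

Total steps: 14. Longest linear sequence: 10 steps (steps 1–5, then 10–14); the naphthalene branch (steps 6–9) joins at step 10.

Steps most likely to fail:

Step 10. The aryne may oligomerise or be captured by the magnesiated sulfonate instead of the naphthyl Grignard reagent, the hindered C8'–Mg bond may be protonated before it is borylated, or part of the addition may occur at C8'. The fallback forms the biaryl bond by Suzuki–Miyaura coupling and keeps the catechol oxygen on C8' instead of delivering it by oxidation. It sets out from 9 and 16 and comes back at 23. Sulfonate cleavage of 9 with NaOMe in MeOH/THF at 25 °C should give (1R,4S)-6-iodo-2-methyl-1,4-dihydro-1,4-epoxynaphthalen-5-ol F1, and silylation (TBSCl, imidazole, DMF) its silyl ether tert-butyl{[(1R,4S)-6-iodo-2-methyl-1,4-dihydro-1,4-epoxynaphthalen-5-yl]oxy}dimethylsilane F2. Bromine–lithium exchange on 16 (n-BuLi, THF, −78 °C) and quench with 2-isopropoxy-4,4,5,5-tetramethyl-1,3,2-dioxaborolane should give the pinacol boronate ArA–B(pin) F3. Coupling of F2 with F3 (Pd(OAc)2, SPhos, anhydrous K3PO4, toluene, 80 °C) should then give 23; the methyl-substituted bicyclic alkene should be too hindered for competing carbopalladation.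

Step 12. Transfer of the oxygen-substituted vinyl group from copper to the hindered trisubstituted alkene may be slow, so that no opening or an uncatalysed syn opening takes over. The fallback accepts the syn course and corrects C2' afterwards. It sets out from 23 and comes back at 25. (1-Ethoxyvinyl)lithium alone (THF, −78 to 0 °C) should open the bridge by the known syn SN2' addition of organolithium reagents to oxabenzonorbornadienes and give the cis carbinol (1S,2S)-7-ArA-8-(tert-butyldimethylsilyloxy)-2-(1-ethoxyethenyl)-3-methyl-1,2-dihydronaphthalen-1-ol F4. The conditions of step 13 should give the cis diketone 1-[(1S,2S)-7-ArK-8-(tert-butyldimethylsilyloxy)-1-hydroxy-3-methyl-1,2-dihydronaphthalen-2-yl]ethan-1-one F5. Its doubly activated C2'–H (α to the ketone and allylic) is then equilibrated with catalytic DBU in CH2Cl2 at 0 °C while all phenols are still silylated, so that no acidic phenol consumes the base. This should lead to 25, because the trans ketol can place both the C1' hydroxyl (peri to O8') and the C2' acetyl group (next to the C3' methyl) pseudoaxial; step 14 then gives 26.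

Step 13. The acid needed for enol ether hydrolysis may ionise the C1' carbinol, with loss of water and aromatisation to the binaphthyl. The fallback unveils the C2' ketone oxidatively and uses no acid. It sets out from 23 and comes back at 26. Vinylmagnesium bromide with CuCl/PPh3 (the same anti SN2' opening, with a simple alkenyl Grignard reagent) should give (1S,2R)-7-ArA-8-(tert-butyldimethylsilyloxy)-2-ethenyl-3-methyl-1,2-dihydronaphthalen-1-ol F6. Tsuji–Wacker oxidation of the terminal vinyl group (PdCl2 (10 mol %), CuCl, O2, DMF/H2O, 25 °C; divalent palladium attacks the monosubstituted alkene in preference to the trisubstituted ring alkene) should give the methyl ketone 1-[(1S,2R)-7-ArA-8-(tert-butyldimethylsilyloxy)-1-hydroxy-3-methyl-1,2-dihydronaphthalen-2-yl]ethan-1-one F7, or 25 if the silyl enol ether is lost under these conditions. The buffered fluoride of step 14 then gives 26.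

**Further compounds**

F1 | step 10 | (1R,4S)-6-iodo-2-methyl-1,4-dihydro-1,4-epoxynaphthalen-5-ol | Oc1c(I)ccc2c1[C@H]1O[C@@H]2C(C)=C1
F2 | step 10 | tert-butyl{[(1R,4S)-6-iodo-2-methyl-1,4-dihydro-1,4-epoxynaphthalen-5-yl]oxy}dimethylsilane | CC(C)(C)[Si](C)(C)Oc1c(I)ccc2c1[C@H]1O[C@@H]2C(C)=C1
F3 | step 10 | ArA–B(pin) (pinacol boronate at C7 of the naphthalene half) | C=C(O[Si](C)(C)C(C)(C)C)c1c(C)cc2ccc(B4OC(C)(C)C(C)(C)O4)c3O[Si](C(C)(C)C)(C(C)(C)C)Oc1c23
F4 | step 12 | (1S,2S)-7-ArA-8-(tert-butyldimethylsilyloxy)-2-(1-ethoxyethenyl)-3-methyl-1,2-dihydronaphthalen-1-ol | CC(C)(C)[Si](C)(C)Oc1c(-c2ccc3cc(C)c(C(=C)O[Si](C)(C)C(C)(C)C)c4O[Si](C(C)(C)C)(C(C)(C)C)Oc2c34)ccc2c1[C@@H](O)[C@@H](C(=C)OCC)C(C)=C2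
F5 | step 12 | 1-[(1S,2S)-7-ArK-8-(tert-butyldimethylsilyloxy)-1-hydroxy-3-methyl-1,2-dihydronaphthalen-2-yl]ethan-1-one | CC(C)(C)[Si](C)(C)Oc1c(-c2ccc3cc(C)c(C(C)=O)c4O[Si](C(C)(C)C)(C(C)(C)C)Oc2c34)ccc2c1[C@@H](O)[C@@H](C(C)=O)C(C)=C2
F6 | step 13 | (1S,2R)-7-ArA-8-(tert-butyldimethylsilyloxy)-2-ethenyl-3-methyl-1,2-dihydronaphthalen-1-ol | CC(C)(C)[Si](C)(C)Oc1c(-c2ccc3cc(C)c(C(=C)O[Si](C)(C)C(C)(C)C)c4O[Si](C(C)(C)C)(C(C)(C)C)Oc2c34)ccc2c1[C@@H](O)[C@H](C=C)C(C)=C2
F7 | step 13 | 1-[(1S,2R)-7-ArA-8-(tert-butyldimethylsilyloxy)-1-hydroxy-3-methyl-1,2-dihydronaphthalen-2-yl]ethan-1-one | CC(C)(C)[Si](C)(C)Oc1c(-c2ccc3cc(C)c(C(=C)O[Si](C)(C)C(C)(C)C)c4O[Si](C(C)(C)C)(C(C)(C)C)Oc2c34)ccc2c1[C@@H](O)[C@H](C(C)=O)C(C)=C2
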